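**Retrosynthetic overview**
- C9–Br comes from C9–OH by Appel inversion; C3=CHBr from a C3 ketone by Wittig olefination; the C3 ketone from allylic oxidation of C3H2; C5H2 from a C5 ketone by reduction and radical deoxygenation.
- Key disconnection: the C6–C1 bond and the C7 carbinol come from a C6–C7 epoxide whose C6 carries a 1-silyloxycyclopent-2-enyl group (semipinacol 1,2-shift of the alkenyl carbon, C5 emerging as a ketone).
- The epoxide comes from C9–OH-directed epoxidation of the C6=C7 alkene with the tertiary oxygen masked as its TMS ether; the C6–C5 bond comes from the Shapiro vinyllithium of (4R,6R)-actinol and cyclopent-2-en-1-one.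
- Ring order: ring A is bought with actinol, the five-membered ring arrives with cyclopentenone, and ring B is formed last by expansion of that five-membered ring in the key step.
- Feature on which the plan rests: the tertiary carbinol C7(CH3)(OH) bonded to spiro C6, with the C7–O bond anti to the C6–C1 bond of the ring B alkene C1=C2 and C5 as the ring B carbon next to C6, which is the imprint of a C6–C7 epoxide opened at C6 with an anti 1,2-shift.

Key step: step 6

Remark: locants are those of the target skeleton (ring B: C1=C2, C3, C4, C5; spiro C6; ring A: C7–C11) and are used for all intermediates; the carbonyl carbon of cyclopentenone becomes C5, its alkene carbons C1 and C2, its CH2 groups C3 and C4; (4R,6R)-actinol is assumed to be purchased enantiopure.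

Step 1
Reactants: 1 (4R,6R)-actinol [(4R,6R)-4-hydroxy-2,2,6-trimethylcyclohexan-1-one]
Product: 2 (4R,6R)-4-hydroxy-2,2,6-trimethylcyclohexanone 2,4,6-triisopropylbenzenesulfonylhydrazone (trisylhydrazone at C6; 9-OH free)
Conditions: TrisNHNH2, HCl (cat.), MeCN, rt
Reagents that add atoms: 2,4,6-triisopropylbenzenesulfonohydrazide, CC(C)c1cc(C(C)C)c(S(=O)(=O)NN)c(C(C)C)c1
Why: Acid-catalysed sulfonylhydrazone formation on the hindered C6 ketone should be slow but clean at room temperature, the sulfonamide nitrogen settling syn to C7–H (the only α-hydrogen), while the C9 carbinol and its configuration are untouched.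

Step 2
Reactants: 2 trisylhydrazone of actinol; 3 cyclopent-2-en-1-one
Product: 6 (1R)-4-(1-hydroxycyclopent-2-en-1-yl)-3,5,5-trimethylcyclohex-3-en-1-ol (diol; both carbinol epimers), via vinyllithium 4 (not isolated), via organocerium reagent 5 (not isolated)
Conditions: s-BuLi (3.3 equiv), TMEDA, THF, −78 → 0 °C; CeCl3, −78 °C; 3, −78 °C
Reagents that add atoms: none
Why: Shapiro reaction in which, after O–H and N–H removal, the third equivalent of base takes the C7 methine proton, loss of sulfinate and N2 then gives the C6 vinyllithium regiospecifically, and its organocerium form should add 1,2 to cyclopentenone without enolisation or conjugate addition; the new carbinol centre forms without control and is erased in step 6.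

Step 3
Reactants: 6 diol
Product: 8 (1R)-3,5,5-trimethyl-4-[1-(trimethylsilyloxy)cyclopent-2-en-1-yl]cyclohex-3-en-1-ol (9-OH free; tertiary oxygen as TMS ether), via bis(trimethylsilyl) ether 7 (not isolated)
Conditions: TMS-imidazole, CH2Cl2, rt; K2CO3, MeOH, 0 °C
Reagents that add atoms: 1-(trimethylsilyl)imidazole, C[Si](C)(C)n1ccnc1
Why: Exhaustive silylation with a powerful silyl donor followed by carbonate-catalysed methanolysis exploits the large rate gap between a secondary and a congested tertiary trimethylsilyl ether, so that the doubly allylic tertiary hydroxyl is masked and only the C9 hydroxyl remains free to bind a metal.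

Step 4
Reactants: 8 homoallylic alcohol with masked tertiary oxygen
Product: 9 C6–C7 epoxide of 8 with the epoxide oxygen cis to the 9-hydroxyl [1,5,5-trimethyl-6-(1-trimethylsilyloxycyclopent-2-en-1-yl)-7-oxabicyclo[4.1.0]heptan-3-ol]
Conditions: VO(acac)2 (cat.), t-BuOOH, toluene, 0 °C → rt
Reagents that add atoms: tert-butyl hydroperoxide, CC(C)(C)OO
Why: Hydroxyl-directed epoxidation of a homoallylic cyclohexenol, in which the vanadium alkoxide at C9 carries the peroxide to the electron-rich C6=C7 alkene from its own face through the conformer with a pseudoaxial C9–O bond, should set C6 and C7 together with the epoxide cis to the C9 oxygen and override the intrinsic facial bias of the ring, while the silylated tertiary oxygen cannot deliver oxidant to either alkene and the cyclopentene is left alone.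

Step 5
Reactants: 9 epoxy alcohol
Product: 10 9-O-TBS ether of 9 [1-(1,6-epoxy-4-TBSO-2,2,6-trimethylcyclohexyl)-1-(trimethylsilyloxy)cyclopent-2-ene; epoxide cis to OTBS]
Conditions: TBSCl, imidazole, DMF, rt
Reagents that add atoms: tert-butyldimethylsilyl chloride, CC(C)(C)[Si](C)(C)Cl
Why: Silyl ether formation on the unhindered secondary C9 alcohol under mildly basic conditions should leave the epoxide and the tertiary silyl ether intact, keeps the C9 oxygen from binding TiCl4 in step 6 and differentiates it from the C5 oxygen later.

Step 6
Reactants: 10 epoxy bis-silyl ether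
Product: 11 (6R,7S,9S)-9-(tert-butyldimethylsilyloxy)-7-hydroxy-7,11,11-trimethylspiro[5.5]undec-1-en-5-one (7-OH cis to 9-OTBS and trans to C1)
Conditions: TiCl4, CH2Cl2, −78 °C
Reagents that add atoms: none
Why: TiCl4 binds the epoxide oxygen and the C6–O bond ionises in concert with a 1,2-shift of the alkenyl carbon of the five-membered ring (the future C1) from the silyloxy carbon to C6, anti to the departing oxygen, after which the silyloxocarbenium ion loses Me3SiCl to give the C5 ketone. The closest known reaction type is the Lewis-acid semipinacol rearrangement of 2,3-epoxy alcohol silyl ethers to β-hydroxy ketones with a quaternary α-carbon. Ring B is closed by ring expansion of the cyclopentene ring through this 1,2-shift (five to six members), not by an exo or endo cyclisation of a chain. C6 is set by inversion at the epoxide carbon, which places C1 trans and C5 cis to the C7 oxygen, and C7 simply keeps its oxygen, so both centres follow from the epoxide face fixed in step 4 and both carbinol epimers converge because that carbon becomes sp2. The step needs opening at C6 in preference to C7 and migration of the sp2 carbon in preference to the ring CH2: the first should be secured by the anchimeric assistance that only C6, next to the silyloxy carbon, can receive, the second by the higher migratory aptitude of an alkenyl group, whose π-system bridges in the transition state.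

Step 7
Reactants: 11 β-hydroxy ketone
Product: 12 9-(tert-butyldimethylsilyloxy)-7,11,11-trimethylspiro[5.5]undec-1-ene-5,7-diol (C5 epimers; C6 C7 C9 as in 11)
Conditions: NaBH4, CeCl3·7H2O, MeOH, −40 → 0 °C
Reagents that add atoms: none
Why: Luche reduction, in which hydride is small enough to reach the C5 carbonyl beside the crowded spiro carbon and the non-basic medium avoids retro-aldol cleavage of the C6–C7 bond; the C5 configuration is not controlled and is erased in step 9.

Step 8
Reactants: 12 diol
Product: 13 O-[9-(tert-butyldimethylsilyloxy)-7-hydroxy-7,11,11-trimethylspiro[5.5]undec-1-en-5-yl] S-methyl dithiocarbonate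
Conditions: NaH (1.1 equiv), THF, 0 °C; CS2; MeI
Reagents that add atoms: carbon disulfide, S=C=S; iodomethane, CI
Why: Xanthate formation (first stage of the Barton–McCombie deoxygenation) should occur at the secondary C5 alkoxide, which adds to the small electrophile CS2, whereas the flanked tertiary C7 hydroxyl gives no stable xanthate, and the slight excess of base is kept low so that a C7 alkoxide cannot close a cyclic thionocarbonate.

Step 9
Reactants: 13 xanthate
Product: 14 (6S,7S,9S)-9-(tert-butyldimethylsilyloxy)-7,11,11-trimethylspiro[5.5]undec-1-en-7-ol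
Conditions: Bu3SnH, AIBN, PhSeSePh (cat.), benzene, 80 °C
Reagents that add atoms: none
Why: Barton–McCombie radical deoxygenation, in which stannyl radical addition to the thiocarbonyl and β-scission give the secondary C5 radical that is reduced to CH2; because this homoallylic radical could close onto C1 and reopen with ring contraction, benzeneselenol formed in situ serves as a very fast hydrogen donor to trap it first, and no stereocentre is created.

Step 10
Reactants: 14 spirocyclic alkene
Product: 15 (6S,7S,9S)-9-(tert-butyldimethylsilyloxy)-7-hydroxy-7,11,11-trimethylspiro[5.5]undec-1-en-3-one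
Conditions: Rh2(cap)4 (dirhodium tetracaprolactamate, cat.), t-BuOOH, K2CO3, CH2Cl2, rt
Reagents that add atoms: tert-butyl hydroperoxide, CC(C)(C)OO
Why: Allylic C–H oxidation by tert-butylperoxy radicals should take place at C3, the only allylic CH2 (C6 is quaternary), and capture of the allyl radical at C3 and not at the neopentyl terminus C1 should give the C1=C2–C3=O enone without alkene transposition, the silyl ether and tertiary alcohol being inert.

Step 11
Reactants: 15 enone
Product: 16 (6S,7S,9S,E)-3-(bromomethylidene)-9-(tert-butyldimethylsilyloxy)-7,11,11-trimethylspiro[5.5]undec-1-en-7-ol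
Conditions: Ph3P(CH2Br)Br, KOtBu, THF, −78 → 0 °C
Reagents that add atoms: (bromomethyl)triphenylphosphonium bromide, [Br-].BrC[P+](c1ccccc1)(c1ccccc1)c1ccccc1
Why: Wittig bromomethylenation of the unhindered enone carbonyl by 1,2-attack of Ph3P=CHBr, the ylide being pre-formed with slightly less base than phosphonium salt so that no C7 alkoxide arises to start vinylogous retro-aldol cleavage of C6–C7; both alkene geometries are to be expected, the E isomer (Br on the C4 side) is separated by chromatography and the Z isomer can be re-equilibrated photochemically.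

Step 12
Reactants: 16 silyl ether
Product: 17 (6S,7S,9S,E)-3-(bromomethylidene)-7,11,11-trimethylspiro[5.5]undec-1-ene-7,9-diol
Conditions: TBAF, THF, 0 °C → rt
Reagents that add atoms: none
Why: Fluoride-induced desilylation should free the C9 hydroxyl, the vinyl bromide, the diene and the tertiary alcohol being inert to fluoride at this temperature.

Step 13
Reactants: 17 diol
Product: 18 (6S,7S,9R,E)-9-bromo-3-(bromomethylidene)-7,11,11-trimethylspiro[5.5]undec-1-en-7-ol (CNP0234157.1)
Conditions: CBr4, P(n-C8H17)3, toluene, 70 °C
Reagents that add atoms: tetrabromomethane, BrC(Br)(Br)Br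
Why: Appel reaction in which the secondary C9 hydroxyl is converted into an alkoxyphosphonium ion that bromide displaces by SN2 with inversion, turning the C9–O bond cis to the C7 hydroxyl into the equatorial C9–Br bond trans to it, while the tertiary C7 hydroxyl is too hindered to be activated.

**Compound list**
1 | (4R,6R)-actinol, (4R,6R)-4-hydroxy-2,2,6-trimethylcyclohexan-1-one | CC1(C)C[C@H](O)C[C@@H](C)C1=O | starting material
2 | trisylhydrazone of 1 (9-OH free) | CC1(C)C[C@H](O)C[C@@H](C)C1=NNS(=O)(=O)c1c(C(C)C)cc(C(C)C)cc1C(C)C | intermediate
3 | cyclopent-2-en-1-one | O=C1C=CCC1 | starting material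
4 | lithium (1R)-4-lithio-3,5,5-trimethylcyclohex-3-en-1-olate (vinyllithium) | CC1(C)C[C@H](O[Li])CC(C)=C1[Li] | intermediate (not isolated)
5 | dichlorocerium analogue of 4 (organocerium reagent) | CC1(C)C[C@H](O[Li])CC(C)=C1[Ce](Cl)Cl | intermediate (not isolated)
6 | (1R)-4-(1-hydroxycyclopent-2-en-1-yl)-3,5,5-trimethylcyclohex-3-en-1-ol | CC1(C)C[C@H](O)CC(C)=C1C2(O)C=CCC2 | intermediate
7 | bis(trimethylsilyl) ether of 6 | CC1(C)C[C@H](O[Si](C)(C)C)CC(C)=C1C2(O[Si](C)(C)C)C=CCC2 | intermediate (not isolated)
8 | (1R)-3,5,5-trimethyl-4-[1-(trimethylsilyloxy)cyclopent-2-en-1-yl]cyclohex-3-en-1-ol | CC1(C)C[C@H](O)CC(C)=C1C2(O[Si](C)(C)C)C=CCC2 | intermediate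
9 | C6–C7 epoxide of 8, epoxide oxygen cis to 9-OH | CC1(C)C[C@H](O)C[C@]2(C)O[C@]12C3(O[Si](C)(C)C)C=CCC3 | intermediate
10 | 1-(1,6-epoxy-4-TBSO-2,2,6-trimethylcyclohexyl)-1-(trimethylsilyloxy)cyclopent-2-ene, epoxide cis to OTBS | CC1(C)C[C@H](O[Si](C)(C)C(C)(C)C)C[C@]2(C)O[C@]12C3(O[Si](C)(C)C)C=CCC3 | intermediate
11 | (6R,7S,9S)-9-(tert-butyldimethylsilyloxy)-7-hydroxy-7,11,11-trimethylspiro[5.5]undec-1-en-5-one | CC1(C)C[C@H](O[Si](C)(C)C(C)(C)C)C[C@](C)(O)[C@@]12C=CCCC2=O | intermediate
12 | 9-(tert-butyldimethylsilyloxy)-7,11,11-trimethylspiro[5.5]undec-1-ene-5,7-diol (C5 epimers) | CC1(C)C[C@H](O[Si](C)(C)C(C)(C)C)C[C@](C)(O)[C@@]12C=CCCC2O | intermediate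
13 | S-methyl xanthate of 12 at the C5 oxygen | CC1(C)C[C@H](O[Si](C)(C)C(C)(C)C)C[C@](C)(O)[C@@]12C=CCCC2OC(=S)SC | intermediate
14 | (6S,7S,9S)-9-(tert-butyldimethylsilyloxy)-7,11,11-trimethylspiro[5.5]undec-1-en-7-ol | CC1(C)C[C@H](O[Si](C)(C)C(C)(C)C)C[C@](C)(O)[C@@]12C=CCCC2 | intermediate
15 | (6S,7S,9S)-9-(tert-butyldimethylsilyloxy)-7-hydroxy-7,11,11-trimethylspiro[5.5]undec-1-en-3-one | CC1(C)C[C@H](O[Si](C)(C)C(C)(C)C)C[C@](C)(O)[C@@]12C=CC(=O)CC2 | intermediate
16 | (6S,7S,9S,E)-3-(bromomethylidene)-9-(tert-butyldimethylsilyloxy)-7,11,11-trimethylspiro[5.5]undec-1-en-7-ol | CC1(C)C[C@H](O[Si](C)(C)C(C)(C)C)C[C@](C)(O)[C@@]12C=C/C(=C/Br)CC2 | intermediate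
17 | (6S,7S,9S,E)-3-(bromomethylidene)-7,11,11-trimethylspiro[5.5]undec-1-ene-7,9-diol | CC1(C)C[C@H](O)C[C@](C)(O)[C@@]12C=C/C(=C/Br)CC2 | intermediate
18 | (6S,7S,9R,E)-9-bromo-3-(bromomethylidene)-7,11,11-trimethylspiro[5.5]undec-1-en-7-ol | CC1(C)C[C@@H](Br)C[C@](C)(O)[C@@]12C=C/C(=C/Br)CC2 | target

Total step count: 13. Longest linear sequence: 13 steps (1 → 18).

**Steps most likely to fail**

Step 6. The epoxide may ionise at C7, the other tertiary carbon, and then eliminate or undergo a different 1,2-shift. The ring CH2 may migrate in place of the alkenyl carbon, or TiCl4 may ionise the tertiary allylic silyl ether. The fallback runs the rearrangement from an aluminium alkoxide chelate. It sets out from 10: the trimethylsilyl group alone is removed (TBAF, 1 equiv, AcOH, THF, −20 °C) to give the free tertiary alcohol 1-(1,6-epoxy-4-TBSO-2,2,6-trimethylcyclohexyl)cyclopent-2-en-1-ol F1. F1 is then heated with Al(OiPr)3 in i-PrOH. The aluminium alkoxide binds the epoxide oxygen, drives the alkenyl shift from within the chelate and reduces the new ketone at once by Meerwein–Ponndorf–Verley hydride transfer, which also removes the retro-aldol hazard. The fallback comes back to the route at diol 12.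

Step 9. The C5 radical may undergo a 1,2-vinyl shift (closure onto C1=C2 and reopening to a ring-contracted tertiary radical at C6) faster than it is reduced, and the xanthate of step 8 may be lost to a cyclic thionocarbonate. The fallback avoids a C5 radical and the C5 alcohol altogether. It sets out from ketone 11, which is condensed with TsNHNH2 (PPTS cat., EtOH, 60 °C, molecular sieves) to the tosylhydrazone of 11 F2. F2 is reduced with catecholborane (CHCl3, 0 °C) and the adduct decomposed with NaOAc·3H2O at reflux, converting C5=N into C5H2 by hydride addition, sulfinate loss and N2 extrusion. It comes back to the route at 14, replacing steps 7 to 9.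

Step 11. The olefination may give poor control of the exocyclic alkene geometry, and base may start vinylogous retro-aldol cleavage. The fallback sets the geometry in a separate, base-free operation. It sets out from enone 15, which is converted by Ramirez olefination (CBr4, PPh3, toluene, 80 °C) into the 3-(dibromomethylidene) compound F3. F3 is then mono-reduced with Bu3SnH and Pd(PPh3)4 (cat.) in toluene at rt; palladium should insert into the less shielded C–Br bond, the one on the side of the flat alkenyl carbon C2, so that the bromine on the C4 side remains. It comes back to the route at 16.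

**Further compounds**
F1 | step 6 | 1-(1,6-epoxy-4-(tert-butyldimethylsilyloxy)-2,2,6-trimethylcyclohexyl)cyclopent-2-en-1-ol, epoxide cis to OTBS | CC1(C)C[C@H](O[Si](C)(C)C(C)(C)C)C[C@]2(C)O[C@]12C3(O)C=CCC3
F2 | step 9 | 4-methylbenzenesulfonylhydrazone of ketone 11 at C5 | CC1(C)C[C@H](O[Si](C)(C)C(C)(C)C)C[C@](C)(O)[C@@]12C=CCCC2=NNS(=O)(=O)c1ccc(C)cc1
F3 | step 11 | 9-(tert-butyldimethylsilyloxy)-3-(dibromomethylidene)-7,11,11-trimethylspiro[5.5]undec-1-en-7-ol | CC1(C)C[C@H](O[Si](C)(C)C(C)(C)C)C[C@](C)(O)[C@@]12C=CC(=C(Br)Br)CC2
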